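**Analysis of the target**

The target is the 3-O-galloyl ester of a flavan-3,4-diol. A chroman (benzo ring A fused to pyran ring C) carries a catechol ring B at C2, the gallate on O3, a free hydroxyl at C4 and phenols at C5 and C7. The three stereocentres are contiguous: C2 (R), C3 (S) and C4 (S). The aryl group at C2 and the acyloxy group at C3 are trans, and the oxygens at C3 and C4 are cis. The C4 hydroxyl is benzylic to a ring with oxygen donors at C5, C7 and C8a, so it ionises under mild acid to a quinone-methide-like cation that is trapped or oligomerises. The C2–O1 bond is benzylic as well, the seven phenols are oxidation-prone, and an ester on a cis-diol can migrate from O3 to O4 under base. The difficulty is therefore setting three adjacent carbinol centres, telling O3 from O4, and avoiding acid once the C4–O bond sits next to ring A. The strategy rests on the O1–C8a aryl ether bond of ring C, the one ring bond that carries no stereochemical information. If it is made last from the C2 hydroxyl and a halide at C8a, then C2, C3 and C4 are the carbinol centres of an open, all-anti 1,3-diarylpropane-1,2,3-triol, on which acyclic stereocontrol applies and each oxygen can carry its own protecting group.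

**Retrosynthetic reasoning**

Phenol protection. Target 26 is traced to the hepta-O-benzyl compound 25. One neutral hydrogenolysis then frees all seven phenols at the very end, after every acid- or base-sensitive operation is over.

O4–Si bond. 25 comes from silyl ether 24. Keeping O4 silylated until after the acylation means only O3 can be esterified, and a buffered fluoride removes the silyl group without acid and without freeing an alkoxide next to the ester.

Ester C–O bond. 24 is cut into chroman-3-ol 21 and the galloyl donor 23, made from acid 22. 21 comes from PMB ether 20 by oxidative ether cleavage, which is orthogonal to the silyl and benzyl ethers.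

O1–C8a bond (key disconnection). 20 is opened to bromo alcohol 19. This cut removes ring C without touching a stereocentre, so the forward reaction only has to join the C2 alkoxide to the brominated carbon C8a with retention at C2. A cut at C2–O1 would demand an inversion at an electron-rich benzylic carbon, and a cut at C4–C4a would demand an acid-promoted arylation. The forward reaction needs base only.

Release of O2. 19 comes from the bis-silyl ether 18, and 18 from alcohol 17. O2 must be masked while C4 is built and then freed alone, so it carries the more labile triethylsilyl group and O4 the more robust tert-butyldimethylsilyl group.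

C4 stereocentre and C4–C4a bond. 17 is traced to ketone 16 through the C4–H bond. A hydride delivered under chelation by the O3 ether gives the 3,4-anti relationship, and the PMB group is chosen on O3 partly because it chelates. Ketone 16 comes from carbinol 15 (configuration at C4 irrelevant), and 15 from aldehyde 10 and the arylmagnesium reagent 14. 14 is made from iodide 13, which derives from 12 and 5-bromoresorcinol 11.

Differentiation of the three oxygens. Aldehyde 10 comes from primary alcohol 9, and 9 from aryl acetal 8 by regioselective reductive opening, which leaves the PMB group on O3 only. 8 comes from alcohol 7 and benzoate 6, and 6 from diol benzoate 5. The acetal spans O3 and the primary oxygen, so O2 is the only oxygen that ever carries the silyl group.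

C2–O and C3–O bonds. 5 is traced to trans-epoxy alcohol 4. A carboxylate opening at the benzylic carbon with inversion turns the trans-epoxide into the 2,3-anti diol derivative. The absolute configuration comes from asymmetric epoxidation of allylic alcohol 3, which is two steps (olefination, reduction) from aldehyde 1 through ester 2.

**Alternatives that were turned down**

Alternative 1: Both carbinol C–O bonds at C3 and C4 are disconnected to the enantiopure flav-3-ene A2. The forward step is a catalytic OsO4 syn-dihydroxylation of the C3=C4 styrenyl bond anti to the C2 aryl group, giving cis-diol A1.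
- For: one step sets two stereocentres, the 3,4-cis relationship follows from syn addition and the 2,3-trans relationship from approach opposite ring B. On these two counts it is shorter than the chosen route and at least as secure.
- Against: everything hangs on the single stereocentre of A2, which is benzylic, allylic and oxygen-bearing. A 2H-chromene of this kind can racemise through reversible electrocyclic opening to an ortho-quinone methide and is readily oxidised to a flavylium ion.
- Against: A1 has two free secondary hydroxyls, so the gallate must be placed by regioselective acylation.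
- Comparison: the chosen strategy is longer but keeps C2 on a configurationally stable sp3 chain, differentiates O3 from O4 from the outset, and lets each stereocentre be corrected independently.

Alternative 2: Ring A is disconnected at C8–C8a and C4a–C5. The forward step is a formal [3+3] cyclocondensation of bis(silyloxy)diene A5 with bromodihydropyranone A4: conjugate addition at the future C8a, acylation at the future C4a, then loss of methanol and HBr to aromatise, giving dihydroflavonol gallate A3.
- For: it is convergent, the 5- and 7-phenols appear unprotected, and the gallate and the C2/C3 stereocentres are installed early on a small ring. It is stronger than the chosen route in protecting-group economy on ring A.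
- Against: the conjugate addition occurs at a carbon bearing O1, so β-elimination can open ring C and destroy C2. The α-acyloxy ketone can epimerise at C3 under the Lewis acid or base the annulation needs.
- Against: A3 is still a C4 ketone. Hydride reduction of 2,3-trans dihydroflavonols favours the 3,4-trans alcohol, the opposite of what is needed, and it must be done next to an ester.
- Comparison: the chosen strategy fixes C4 on the open chain under chelation control and has no ring-A annulation risk.

Alternative 3: The C4–C4a bond is disconnected to aryl ether aldehyde A7. The forward step is a Lewis-acid-promoted intramolecular Friedel–Crafts hydroxyalkylation, in which an ortho carbon of the 3,5-dibenzyloxyphenoxy ring attacks the aldehyde to give A6, the same compound as 25.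
- For: it is the most direct route, since A6 is one hydrogenolysis from the target. Regiochemistry is unambiguous because the two ortho positions are equivalent.
- Against: the C4 carbinol is formed under ionising conditions, and its C–O bond is more labile towards the Lewis acid than the aldehyde is. Epimerisation to the 3,4-trans isomer and a second arylation (the reaction that builds proanthocyanidins) are therefore expected.
- Against: the α-acyloxy aldehyde A7 is prone to epimerisation and elimination, and its C2 aryl ether would have to be made by substitution at an electron-rich benzylic carbon.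
- Comparison: the chosen strategy is longer, but it never exposes the C4–O bond to acid and sets C4 by a predictable chelation model.

Key step: step 16

Remark: the target is taken as the (2R,3S,4S) isomer (2,3-trans-3,4-cis) encoded in its SMILES, and 3,4,5-tris(benzyloxy)benzoic acid 22 is used as a purchasable starting material in place of gallic acid.

**Route**

Step 1
Reactants: 1 3,4-bis(benzyloxy)benzaldehyde
Product: 2 ethyl (E)-3-[3,4-bis(benzyloxy)phenyl]prop-2-enoate
Conditions: triethyl phosphonoacetate, NaH, THF, 0 °C → rt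
Reagents that add atoms: triethyl phosphonoacetate, CCOC(=O)CP(=O)(OCC)OCC
Why: Horner–Wadsworth–Emmons olefination of an aromatic aldehyde with a stabilised phosphonate anion gives the (E)-cinnamate almost exclusively.

Step 2
Reactants: 2 ethyl (E)-3-[3,4-bis(benzyloxy)phenyl]prop-2-enoate
Product: 3 (E)-3-[3,4-bis(benzyloxy)phenyl]prop-2-en-1-ol
Conditions: iBu2AlH (2.2 equiv), CH2Cl2, −78 °C; aq. KNaC4H4O6
Reagents that add atoms: none
Why: 1,2-reduction of the conjugated ester by iBu2AlH gives the allylic alcohol and leaves the double bond and the benzyl ethers alone.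

Step 3
Reactants: 3 (E)-3-[3,4-bis(benzyloxy)phenyl]prop-2-en-1-ol
Product: 5 (1R,2S)-1-[3,4-bis(benzyloxy)phenyl]-2,3-dihydroxypropyl benzoate, via epoxy alcohol 4 (not isolated)
Conditions: Ti(OiPr)4 (10 mol%), L-(+)-diisopropyl tartrate (12 mol%), tBuOOH (2 equiv), 4 Å MS, CH2Cl2, −20 °C; then P(OMe)3; then Ti(OiPr)4 (1.5 equiv), PhCO2H (1.5 equiv), −20 → 0 °C
Reagents that add atoms: tert-butyl hydroperoxide, CC(C)(C)OO; benzoic acid, O=C(O)c1ccccc1
Why: Sharpless asymmetric epoxidation with the L-(+)-tartrate gives the (2S,3S)-epoxy alcohol 4, which fixes C3 and the oxygen that becomes O3; because 4-alkoxyphenyl glycidols are labile, 4 is opened in the same flask by Ti(OiPr)4-assisted delivery of benzoate to the benzylic carbon with inversion, which sets C2 and the 2,3-anti relationship.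

Step 4
Reactants: 5 (1R,2S)-1-[3,4-bis(benzyloxy)phenyl]-2,3-dihydroxypropyl benzoate
Product: 6 (R)-[3,4-bis(benzyloxy)phenyl][(4S)-2-(4-methoxyphenyl)-1,3-dioxolan-4-yl]methyl benzoate (both epimers at the acetal carbon)
Conditions: 4-MeOC6H4CH(OMe)2, PPTS (cat.), CH2Cl2, rt
Reagents that add atoms: 4-methoxybenzaldehyde dimethyl acetal, COc1ccc(C(OC)OC)cc1
Why: acid-catalysed transacetalisation closes a dioxolane on the terminal 1,2-diol; it is done at once so that the benzoate has no free hydroxyl to migrate to, and the acetal centre is destroyed in step 7.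

Step 5
Reactants: 6 (R)-[3,4-bis(benzyloxy)phenyl][(4S)-2-(4-methoxyphenyl)-1,3-dioxolan-4-yl]methyl benzoate
Product: 7 (R)-[3,4-bis(benzyloxy)phenyl][(4S)-2-(4-methoxyphenyl)-1,3-dioxolan-4-yl]methanol
Conditions: K2CO3 (cat.), MeOH, 0 °C → rt
Reagents that add atoms: none
Why: base-catalysed methanolysis removes the benzoate; the acetal and the benzyl ethers are inert to methoxide.

Step 6
Reactants: 7 (R)-[3,4-bis(benzyloxy)phenyl][(4S)-2-(4-methoxyphenyl)-1,3-dioxolan-4-yl]methanol
Product: 8 [(R)-[3,4-bis(benzyloxy)phenyl][(4S)-2-(4-methoxyphenyl)-1,3-dioxolan-4-yl]methoxy]triethylsilane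
Conditions: Et3SiCl, imidazole, DMF, 0 °C
Reagents that add atoms: chlorotriethylsilane, CC[Si](Cl)(CC)CC
Why: silylation of the secondary benzylic alcohol; the triethylsilyl group does not chelate in step 13 and can later be removed in the presence of a tert-butyldimethylsilyl ether.

Step 7
Reactants: 8 [(R)-[3,4-bis(benzyloxy)phenyl][(4S)-2-(4-methoxyphenyl)-1,3-dioxolan-4-yl]methoxy]triethylsilane
Product: 9 (2S,3R)-3-[3,4-bis(benzyloxy)phenyl]-2-[(4-methoxybenzyl)oxy]-3-[(triethylsilyl)oxy]propan-1-ol
Conditions: iBu2AlH (3 equiv), CH2Cl2, −78 → 0 °C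
Reagents that add atoms: none
Why: regioselective reductive opening of the aryl acetal: aluminium binds the less hindered primary oxygen, that C–O bond breaks and hydride quenches the oxocarbenium ion, leaving the PMB ether on O3 and a free primary alcohol; both acetal epimers converge.

Step 8
Reactants: 9 (2S,3R)-3-[3,4-bis(benzyloxy)phenyl]-2-[(4-methoxybenzyl)oxy]-3-[(triethylsilyl)oxy]propan-1-ol
Product: 10 (2R,3R)-3-[3,4-bis(benzyloxy)phenyl]-2-[(4-methoxybenzyl)oxy]-3-[(triethylsilyl)oxy]propanal
Conditions: Dess–Martin periodinane, NaHCO3, CH2Cl2, 0 °C → rt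
Reagents that add atoms: none
Why: buffered Dess–Martin oxidation gives the α-alkoxy aldehyde without epimerisation; it is used crude in step 11.

Step 9
Reactants: 11 5-bromobenzene-1,3-diol (5-bromoresorcinol)
Product: 12 1,3-bis(benzyloxy)-5-bromobenzene
Conditions: BnBr, K2CO3, DMF, rt → 60 °C
Reagents that add atoms: benzyl bromide, BrCc1ccccc1
Why: Williamson etherification of both phenols.

Step 10
Reactants: 12 1,3-bis(benzyloxy)-5-bromobenzene
Product: 13 1,5-bis(benzyloxy)-3-bromo-2-iodobenzene
Conditions: NIS, CF3CO2H (cat.), MeCN, 0 °C → rt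
Reagents that add atoms: N-iodosuccinimide, O=C1CCC(=O)N1I
Why: electrophilic aromatic iodination; the position para to one benzyloxy group and ortho to the other (next to bromine) is expected to react in preference to the position flanked by both ethers, as in formylation and halogenation of 3,5-dialkoxybromobenzenes.

Step 11
Reactants: 13 1,5-bis(benzyloxy)-3-bromo-2-iodobenzene; 10 (2R,3R)-3-[3,4-bis(benzyloxy)phenyl]-2-[(4-methoxybenzyl)oxy]-3-[(triethylsilyl)oxy]propanal
Product: 15 (2S,3R)-1-[2,4-bis(benzyloxy)-6-bromophenyl]-3-[3,4-bis(benzyloxy)phenyl]-2-[(4-methoxybenzyl)oxy]-3-[(triethylsilyl)oxy]propan-1-ol as a mixture of C1 epimers, via arylmagnesium chloride 14 (not isolated)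
Conditions: iPrMgCl·LiCl, THF, −40 °C; then 10, −40 → −20 °C; aq. NH4Cl
Reagents that add atoms: none
Why: iodine–magnesium exchange is much faster at C–I than at C–Br and the ortho-bromoarylmagnesium chloride 14 is stable towards aryne formation at these temperatures; its 1,2-addition to the aldehyde forms the C4–C4a bond, and the carbinol configuration does not matter because it is erased in step 12.

Step 12
Reactants: 15 (2S,3R)-1-[2,4-bis(benzyloxy)-6-bromophenyl]-3-[3,4-bis(benzyloxy)phenyl]-2-[(4-methoxybenzyl)oxy]-3-[(triethylsilyl)oxy]propan-1-ol (C1 epimers)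
Product: 16 (2R,3R)-1-[2,4-bis(benzyloxy)-6-bromophenyl]-3-[3,4-bis(benzyloxy)phenyl]-2-[(4-methoxybenzyl)oxy]-3-[(triethylsilyl)oxy]propan-1-one
Conditions: Dess–Martin periodinane, NaHCO3, CH2Cl2, rt
Reagents that add atoms: none
Why: Dess–Martin oxidation converts both epimers into one aryl ketone under neutral conditions that spare the α-stereocentre and the silyl ether.

Step 13
Reactants: 16 (2R,3R)-1-[2,4-bis(benzyloxy)-6-bromophenyl]-3-[3,4-bis(benzyloxy)phenyl]-2-[(4-methoxybenzyl)oxy]-3-[(triethylsilyl)oxy]propan-1-one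
Product: 17 (1S,2S,3R)-1-[2,4-bis(benzyloxy)-6-bromophenyl]-3-[3,4-bis(benzyloxy)phenyl]-2-[(4-methoxybenzyl)oxy]-3-[(triethylsilyl)oxy]propan-1-ol
Conditions: Zn(BH4)2, Et2O, −30 → 0 °C
Reagents that add atoms: none
Why: chelation-controlled (Cram chelate) reduction: divalent zinc bridges the carbonyl oxygen and the PMB ether oxygen on the α-carbon, and hydride adds to the face of the five-membered chelate away from the C2 side chain, giving the 3,4-anti (1S) alcohol; the bulky silyl ether on O2 does not compete as a chelating group.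

Step 14
Reactants: 17 (1S,2S,3R)-1-[2,4-bis(benzyloxy)-6-bromophenyl]-3-[3,4-bis(benzyloxy)phenyl]-2-[(4-methoxybenzyl)oxy]-3-[(triethylsilyl)oxy]propan-1-ol
Product: 18 (1S,2R,3R)-1-[2,4-bis(benzyloxy)-6-bromophenyl]-3-[3,4-bis(benzyloxy)phenyl]-1-[(tert-butyldimethylsilyl)oxy]-2-[(4-methoxybenzyl)oxy]-3-[(triethylsilyl)oxy]propane
Conditions: tBuMe2SiOTf, 2,6-lutidine, CH2Cl2, −78 → 0 °C
Reagents that add atoms: tert-butyldimethylsilyl trifluoromethanesulfonate, CC(C)(C)[Si](C)(C)OS(=O)(=O)C(F)(F)F
Why: the silyl triflate silylates the hindered benzylic alcohol under buffered conditions that do not ionise it; the configuration is unchanged (the descriptor at C2 changes only through the priority rules).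

Step 15
Reactants: 18 (1S,2R,3R)-1-[2,4-bis(benzyloxy)-6-bromophenyl]-3-[3,4-bis(benzyloxy)phenyl]-1-[(tert-butyldimethylsilyl)oxy]-2-[(4-methoxybenzyl)oxy]-3-[(triethylsilyl)oxy]propane
Product: 19 (1R,2R,3S)-3-[2,4-bis(benzyloxy)-6-bromophenyl]-1-[3,4-bis(benzyloxy)phenyl]-3-[(tert-butyldimethylsilyl)oxy]-2-[(4-methoxybenzyl)oxy]propan-1-ol
Conditions: HF·pyridine, pyridine, THF, 0 °C
Reagents that add atoms: none
Why: selective desilylation: the triethylsilyl ether on the unhindered benzylic oxygen is cleaved much faster than the tert-butyldimethylsilyl ether next to the 2,6-disubstituted arene, and pyridine-buffered fluoride is not acidic enough to ionise C4.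

Step 16
Reactants: 19 (1R,2R,3S)-3-[2,4-bis(benzyloxy)-6-bromophenyl]-1-[3,4-bis(benzyloxy)phenyl]-3-[(tert-butyldimethylsilyl)oxy]-2-[(4-methoxybenzyl)oxy]propan-1-ol
Product: 20 (2R,3R,4S)-5,7-bis(benzyloxy)-2-[3,4-bis(benzyloxy)phenyl]-4-[(tert-butyldimethylsilyl)oxy]-3-[(4-methoxybenzyl)oxy]chromane (2,3-trans-3,4-cis)
Conditions: CuI (20 mol%), 1,10-phenanthroline (40 mol%), Cs2CO3 (2 equiv), toluene, 110 °C, argon
Reagents that add atoms: none
Why: Cs2CO3 deprotonates the C2 hydroxyl and the alkoxide binds phenanthroline-ligated monovalent copper; oxidative addition of the neighbouring C8a–Br bond gives a trivalent copper aryl alkoxide held in a seven-membered metallacycle, and C–O reductive elimination forms the O1–C8a bond and returns monovalent copper. The closest known reaction type is the intramolecular Ullmann-type O-arylation of secondary alcohols with aryl bromides used to close chromans and dihydrobenzofurans. Ring C closes in a 6-exo mode at the arene carbon, the departing bromide lying outside the new ring. No stereocentre is created: the C2–O bond is never broken, so C2 keeps its configuration, and neither C3 nor C4 has an acidic hydrogen under carbonate base, so the all-anti chain maps onto the 2,3-trans-3,4-cis chroman. The step needs chemoselectivity only, and the substrate provides it: O3 is a PMB ether (a free O3 would close the five-membered dihydrobenzofuran instead) and O4 is a silyl ether, so the C2 alkoxide is the sole nucleophile able to reach C8a. Carbonate base in toluene is chosen because both benzylic C–O bonds, at C2 and at C4, would ionise under the acidic closures common in flavan chemistry. The two benzyloxy groups are meta to the bromide and should not slow the oxidative addition much, and the product can adopt a half-chair with the C2 aryl and C3 alkoxy groups equatorial and the C4 silyloxy group axial.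

Step 17
Reactants: 20 (2R,3R,4S)-5,7-bis(benzyloxy)-2-[3,4-bis(benzyloxy)phenyl]-4-[(tert-butyldimethylsilyl)oxy]-3-[(4-methoxybenzyl)oxy]chromane
Product: 21 (2R,3R,4S)-5,7-bis(benzyloxy)-2-[3,4-bis(benzyloxy)phenyl]-4-[(tert-butyldimethylsilyl)oxy]chroman-3-ol
Conditions: DDQ (1.2 equiv), CH2Cl2/pH 7 phosphate buffer (10:1), 0 °C
Reagents that add atoms: none
Why: oxidative PMB cleavage: DDQ abstracts hydride from the freely rotating 4-methoxybenzylic CH2 and water hydrolyses the oxocarbenium ion; the C4–H bond of the chroman is pseudo-equatorial (the silyloxy group is axial to avoid the C5 benzyloxy group) and so poorly aligned with the ring A π system, which together with low temperature and limiting oxidant should keep it intact.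

Step 18
Reactants: 21 (2R,3R,4S)-5,7-bis(benzyloxy)-2-[3,4-bis(benzyloxy)phenyl]-4-[(tert-butyldimethylsilyl)oxy]chroman-3-ol; 22 3,4,5-tris(benzyloxy)benzoic acid
Product: 24 (2R,3R,4S)-5,7-bis(benzyloxy)-2-[3,4-bis(benzyloxy)phenyl]-4-[(tert-butyldimethylsilyl)oxy]chroman-3-yl 3,4,5-tris(benzyloxy)benzoate, via acid chloride 23 (not isolated)
Conditions: 22, (COCl)2, DMF (cat.), CH2Cl2, rt; then 21, Et3N, DMAP, CH2Cl2, 0 °C → rt
Reagents that add atoms: none
Why: DMAP-catalysed acylation of the hindered secondary alcohol with the acid chloride; O4 is blocked, so only O3 is esterified and no stereocentre is touched.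

Step 19
Reactants: 24 (2R,3R,4S)-5,7-bis(benzyloxy)-2-[3,4-bis(benzyloxy)phenyl]-4-[(tert-butyldimethylsilyl)oxy]chroman-3-yl 3,4,5-tris(benzyloxy)benzoate
Product: 25 (2R,3S,4S)-5,7-bis(benzyloxy)-2-[3,4-bis(benzyloxy)phenyl]-4-hydroxychroman-3-yl 3,4,5-tris(benzyloxy)benzoate
Conditions: Bu4NF, AcOH (1:1), THF, 0 °C → rt
Reagents that add atoms: none
Why: fluoride-induced desilylation; acetic acid protonates the C4 alkoxide as it forms, which suppresses migration of the cis ester from O3 to O4, and the medium is too weakly acidic to ionise C4.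

Step 20
Reactants: 25 (2R,3S,4S)-5,7-bis(benzyloxy)-2-[3,4-bis(benzyloxy)phenyl]-4-hydroxychroman-3-yl 3,4,5-tris(benzyloxy)benzoate
Product: 26 (2R,3S,4S)-2-(3,4-dihydroxyphenyl)-4,5,7-trihydroxychroman-3-yl 3,4,5-trihydroxybenzoate (target)
Conditions: H2 (1 atm), Pd(OH)2/C, THF/MeOH, rt
Reagents that add atoms: none
Why: catalytic hydrogenolysis of the seven aryl benzyl ethers under neutral conditions; without acid the secondary benzylic C2–O1 and C4–OH bonds should react much more slowly, and the reaction is stopped once the benzyl ethers are consumed.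

**Compound list**

1 | 3,4-bis(benzyloxy)benzaldehyde | O=Cc1ccc(OCc2ccccc2)c(OCc2ccccc2)c1 | starting material
2 | ethyl (E)-3-[3,4-bis(benzyloxy)phenyl]prop-2-enoate | CCOC(=O)/C=C/c1ccc(OCc2ccccc2)c(OCc2ccccc2)c1 | intermediate
3 | (E)-3-[3,4-bis(benzyloxy)phenyl]prop-2-en-1-ol | OC/C=C/c1ccc(OCc2ccccc2)c(OCc2ccccc2)c1 | intermediate
4 | [(2S,3S)-3-[3,4-bis(benzyloxy)phenyl]oxiran-2-yl]methanol (not isolated) | OC[C@@H]1O[C@H]1c1ccc(OCc2ccccc2)c(OCc2ccccc2)c1 | intermediate
5 | (1R,2S)-1-[3,4-bis(benzyloxy)phenyl]-2,3-dihydroxypropyl benzoate | O=C(O[C@H](c1ccc(OCc2ccccc2)c(OCc2ccccc2)c1)[C@@H](O)CO)c1ccccc1 | intermediate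
6 | (R)-[3,4-bis(benzyloxy)phenyl][(4S)-2-(4-methoxyphenyl)-1,3-dioxolan-4-yl]methyl benzoate (acetal epimers) | O=C(O[C@H](c1ccc(OCc2ccccc2)c(OCc2ccccc2)c1)[C@@H]1COC(c2ccc(OC)cc2)O1)c1ccccc1 | intermediate
7 | (R)-[3,4-bis(benzyloxy)phenyl][(4S)-2-(4-methoxyphenyl)-1,3-dioxolan-4-yl]methanol (acetal epimers) | O[C@H](c1ccc(OCc2ccccc2)c(OCc2ccccc2)c1)[C@@H]1COC(c2ccc(OC)cc2)O1 | intermediate
8 | [(R)-[3,4-bis(benzyloxy)phenyl][(4S)-2-(4-methoxyphenyl)-1,3-dioxolan-4-yl]methoxy]triethylsilane (acetal epimers) | CC[Si](CC)(CC)O[C@H](c1ccc(OCc2ccccc2)c(OCc2ccccc2)c1)[C@@H]1COC(c2ccc(OC)cc2)O1 | intermediate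
9 | (2S,3R)-3-[3,4-bis(benzyloxy)phenyl]-2-[(4-methoxybenzyl)oxy]-3-[(triethylsilyl)oxy]propan-1-ol | CC[Si](CC)(CC)O[C@H](c1ccc(OCc2ccccc2)c(OCc2ccccc2)c1)[C@@H](OCc1ccc(OC)cc1)CO | intermediate
10 | (2R,3R)-3-[3,4-bis(benzyloxy)phenyl]-2-[(4-methoxybenzyl)oxy]-3-[(triethylsilyl)oxy]propanal | CC[Si](CC)(CC)O[C@H](c1ccc(OCc2ccccc2)c(OCc2ccccc2)c1)[C@@H](OCc1ccc(OC)cc1)C=O | intermediate
11 | 5-bromobenzene-1,3-diol (5-bromoresorcinol) | Oc1cc(O)cc(Br)c1 | starting material
12 | 1,3-bis(benzyloxy)-5-bromobenzene | Brc1cc(OCc2ccccc2)cc(OCc2ccccc2)c1 | intermediate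
13 | 1,5-bis(benzyloxy)-3-bromo-2-iodobenzene | Ic1c(Br)cc(OCc2ccccc2)cc1OCc1ccccc1 | intermediate
14 | [2,4-bis(benzyloxy)-6-bromophenyl]magnesium chloride (not isolated) | Cl[Mg]c1c(Br)cc(OCc2ccccc2)cc1OCc1ccccc1 | intermediate
15 | (2S,3R)-1-[2,4-bis(benzyloxy)-6-bromophenyl]-3-[3,4-bis(benzyloxy)phenyl]-2-[(4-methoxybenzyl)oxy]-3-[(triethylsilyl)oxy]propan-1-ol (both C1 epimers) | CC[Si](CC)(CC)O[C@H](c1ccc(OCc2ccccc2)c(OCc2ccccc2)c1)[C@@H](OCc1ccc(OC)cc1)C(O)c1c(Br)cc(OCc2ccccc2)cc1OCc1ccccc1 | intermediate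
16 | (2R,3R)-1-[2,4-bis(benzyloxy)-6-bromophenyl]-3-[3,4-bis(benzyloxy)phenyl]-2-[(4-methoxybenzyl)oxy]-3-[(triethylsilyl)oxy]propan-1-one | CC[Si](CC)(CC)O[C@H](c1ccc(OCc2ccccc2)c(OCc2ccccc2)c1)[C@@H](OCc1ccc(OC)cc1)C(=O)c1c(Br)cc(OCc2ccccc2)cc1OCc1ccccc1 | intermediate
17 | (1S,2S,3R)-1-[2,4-bis(benzyloxy)-6-bromophenyl]-3-[3,4-bis(benzyloxy)phenyl]-2-[(4-methoxybenzyl)oxy]-3-[(triethylsilyl)oxy]propan-1-ol | CC[Si](CC)(CC)O[C@H](c1ccc(OCc2ccccc2)c(OCc2ccccc2)c1)[C@@H](OCc1ccc(OC)cc1)[C@@H](O)c1c(Br)cc(OCc2ccccc2)cc1OCc1ccccc1 | intermediate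
18 | (1S,2R,3R)-1-[2,4-bis(benzyloxy)-6-bromophenyl]-3-[3,4-bis(benzyloxy)phenyl]-1-[(tert-butyldimethylsilyl)oxy]-2-[(4-methoxybenzyl)oxy]-3-[(triethylsilyl)oxy]propane | CC[Si](CC)(CC)O[C@H](c1ccc(OCc2ccccc2)c(OCc2ccccc2)c1)[C@@H](OCc1ccc(OC)cc1)[C@@H](O[Si](C)(C)C(C)(C)C)c1c(Br)cc(OCc2ccccc2)cc1OCc1ccccc1 | intermediate
19 | (1R,2R,3S)-3-[2,4-bis(benzyloxy)-6-bromophenyl]-1-[3,4-bis(benzyloxy)phenyl]-3-[(tert-butyldimethylsilyl)oxy]-2-[(4-methoxybenzyl)oxy]propan-1-ol | O[C@H](c1ccc(OCc2ccccc2)c(OCc2ccccc2)c1)[C@@H](OCc1ccc(OC)cc1)[C@@H](O[Si](C)(C)C(C)(C)C)c1c(Br)cc(OCc2ccccc2)cc1OCc1ccccc1 | intermediate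
20 | (2R,3R,4S)-5,7-bis(benzyloxy)-2-[3,4-bis(benzyloxy)phenyl]-4-[(tert-butyldimethylsilyl)oxy]-3-[(4-methoxybenzyl)oxy]chromane | COc1ccc(CO[C@@H]2[C@@H](c3ccc(OCc4ccccc4)c(OCc4ccccc4)c3)Oc3cc(OCc4ccccc4)cc(OCc4ccccc4)c3[C@@H]2O[Si](C)(C)C(C)(C)C)cc1 | intermediate
21 | (2R,3R,4S)-5,7-bis(benzyloxy)-2-[3,4-bis(benzyloxy)phenyl]-4-[(tert-butyldimethylsilyl)oxy]chroman-3-ol | O[C@@H]1[C@@H](c2ccc(OCc3ccccc3)c(OCc3ccccc3)c2)Oc2cc(OCc3ccccc3)cc(OCc3ccccc3)c2[C@@H]1O[Si](C)(C)C(C)(C)C | intermediate
22 | 3,4,5-tris(benzyloxy)benzoic acid | O=C(O)c1cc(OCc2ccccc2)c(OCc2ccccc2)c(OCc2ccccc2)c1 | starting material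
23 | 3,4,5-tris(benzyloxy)benzoyl chloride (not isolated) | O=C(Cl)c1cc(OCc2ccccc2)c(OCc2ccccc2)c(OCc2ccccc2)c1 | intermediate
24 | (2R,3R,4S)-5,7-bis(benzyloxy)-2-[3,4-bis(benzyloxy)phenyl]-4-[(tert-butyldimethylsilyl)oxy]chroman-3-yl 3,4,5-tris(benzyloxy)benzoate | O=C(O[C@@H]1[C@@H](c2ccc(OCc3ccccc3)c(OCc3ccccc3)c2)Oc2cc(OCc3ccccc3)cc(OCc3ccccc3)c2[C@@H]1O[Si](C)(C)C(C)(C)C)c1cc(OCc2ccccc2)c(OCc2ccccc2)c(OCc2ccccc2)c1 | intermediate
25 | (2R,3S,4S)-5,7-bis(benzyloxy)-2-[3,4-bis(benzyloxy)phenyl]-4-hydroxychroman-3-yl 3,4,5-tris(benzyloxy)benzoate | O=C(O[C@@H]1[C@@H](c2ccc(OCc3ccccc3)c(OCc3ccccc3)c2)Oc2cc(OCc3ccccc3)cc(OCc3ccccc3)c2[C@@H]1O)c1cc(OCc2ccccc2)c(OCc2ccccc2)c(OCc2ccccc2)c1 | intermediate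
26 | (2R,3S,4S)-2-(3,4-dihydroxyphenyl)-4,5,7-trihydroxychroman-3-yl 3,4,5-trihydroxybenzoate | O=C(O[C@@H]1[C@@H](c2ccc(O)c(O)c2)Oc2cc(O)cc(O)c2[C@@H]1O)c1cc(O)c(O)c(O)c1 | target

**Step count and risk**

Total step count: 20. Longest linear sequence: 18 steps (1 → 26 through steps 1–8 and 11–20); steps 9 and 10 prepare the ring A fragment.

Step 16 (key step). The ring closure may stall, with protodebromination taking over, because a hindered secondary alkoxide has to meet an ortho-substituted aryl bromide. The C2 alkoxide may also be drained by a 1,5 oxygen-to-oxygen silyl shift from O4 at 110 °C. Fallback: set out from 17 and remove the silyl problem altogether. Bu4NF/AcOH cleaves the triethylsilyl ether to give the 1,3-diol F1. In F1 only O2 can reach C8a, since O4 would have to close a four-membered ring, so the same CuI/1,10-phenanthroline/Cs2CO3 coupling gives the chroman-4-ol F2. If copper is too slow, Pd(OAc)2 with a bulky di-tert-butyl biaryl phosphine can be used. Silylation of F2 with tBuMe2SiOTf/2,6-lutidine rejoins the route at 20. This detour also makes the selective desilylation of step 15 unnecessary.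

Step 3. The electron-rich epoxide may open with partial loss of stereochemical fidelity, by ionisation to a 4-alkoxybenzylic cation before benzoate is delivered, which would erode the configuration at C2. Fallback: C2 is corrected late by reduction instead of substitution. The material is carried on as a C2-epimer mixture (step 13 depends only on C3), setting out from 19 as a mixture of C1 epimers. Dess–Martin oxidation of the only free hydroxyl gives the aryl ketone F3, and Zn(BH4)2 reduction under chelation by the O3 PMB ether returns the 1,2-anti alcohol, rejoining the route at 19 as a single isomer.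

Step 17. Hydride abstraction by DDQ at the doubly activated C4–H or C2–H of the chroman may compete with PMB cleavage and over-oxidise ring C. Fallback: remove the PMB group before the chroman exists and rely on regioselective acylation at the end.
- Set out from 18. DDQ gives the alcohol F4; in the open chain the 2,6-disubstituted arene is twisted out of conjugation with C4–H.
- tBuMe2SiOTf/2,6-lutidine gives the bis(tert-butyldimethylsilyl) ether F5.
- Buffered HF·pyridine frees O2 to give the alcohol F6.
- The CuI-catalysed closure gives the 3,4-bis(silyloxy)chroman F7.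
- Bu4NF/AcOH gives the cis-diol F8.
- Acid chloride 23 is expected to acylate the equatorial, non-benzylic O3 in preference to the axial O4 next to the C5 benzyloxy group, rejoining the route at 25.

Step 20. Hydrogenolysis may go beyond the benzyl ethers and cleave the axial benzylic C4–O bond (giving the 4-deoxy compound), or the free C4 hydroxyl may ionise on the catalyst surface. Fallback: keep the silyl ether as a shield during hydrogenolysis. Set out from 24; H2 over Pd(OH)2/C gives the heptaphenol silyl ether F9, and Et3N·3HF in MeCN then removes the silyl group to reach 26.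

**Further compounds**

F1 | step 16 | (1S,2R,3R)-1-[2,4-bis(benzyloxy)-6-bromophenyl]-3-[3,4-bis(benzyloxy)phenyl]-2-[(4-methoxybenzyl)oxy]propane-1,3-diol | O[C@H](c1ccc(OCc2ccccc2)c(OCc2ccccc2)c1)[C@@H](OCc1ccc(OC)cc1)[C@@H](O)c1c(Br)cc(OCc2ccccc2)cc1OCc1ccccc1
F2 | step 16 | (2R,3S,4S)-5,7-bis(benzyloxy)-2-[3,4-bis(benzyloxy)phenyl]-3-[(4-methoxybenzyl)oxy]chroman-4-ol | COc1ccc(CO[C@@H]2[C@@H](c3ccc(OCc4ccccc4)c(OCc4ccccc4)c3)Oc3cc(OCc4ccccc4)cc(OCc4ccccc4)c3[C@@H]2O)cc1
F3 | step 3 | (2S,3S)-3-[2,4-bis(benzyloxy)-6-bromophenyl]-1-[3,4-bis(benzyloxy)phenyl]-3-[(tert-butyldimethylsilyl)oxy]-2-[(4-methoxybenzyl)oxy]propan-1-one | O=C(c1ccc(OCc2ccccc2)c(OCc2ccccc2)c1)[C@@H](OCc1ccc(OC)cc1)[C@@H](O[Si](C)(C)C(C)(C)C)c1c(Br)cc(OCc2ccccc2)cc1OCc1ccccc1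
F4 | step 17 | (1S,2R,3R)-1-[2,4-bis(benzyloxy)-6-bromophenyl]-3-[3,4-bis(benzyloxy)phenyl]-1-[(tert-butyldimethylsilyl)oxy]-3-[(triethylsilyl)oxy]propan-2-ol | CC[Si](CC)(CC)O[C@H](c1ccc(OCc2ccccc2)c(OCc2ccccc2)c1)[C@@H](O)[C@@H](O[Si](C)(C)C(C)(C)C)c1c(Br)cc(OCc2ccccc2)cc1OCc1ccccc1
F5 | step 17 | (1S,2R,3R)-1-[2,4-bis(benzyloxy)-6-bromophenyl]-3-[3,4-bis(benzyloxy)phenyl]-1,2-bis[(tert-butyldimethylsilyl)oxy]-3-[(triethylsilyl)oxy]propane | CC[Si](CC)(CC)O[C@H](c1ccc(OCc2ccccc2)c(OCc2ccccc2)c1)[C@@H](O[Si](C)(C)C(C)(C)C)[C@@H](O[Si](C)(C)C(C)(C)C)c1c(Br)cc(OCc2ccccc2)cc1OCc1ccccc1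
F6 | step 17 | (1R,2R,3S)-3-[2,4-bis(benzyloxy)-6-bromophenyl]-1-[3,4-bis(benzyloxy)phenyl]-2,3-bis[(tert-butyldimethylsilyl)oxy]propan-1-ol | O[C@H](c1ccc(OCc2ccccc2)c(OCc2ccccc2)c1)[C@@H](O[Si](C)(C)C(C)(C)C)[C@@H](O[Si](C)(C)C(C)(C)C)c1c(Br)cc(OCc2ccccc2)cc1OCc1ccccc1
F7 | step 17 | (2R,3R,4S)-5,7-bis(benzyloxy)-2-[3,4-bis(benzyloxy)phenyl]-3,4-bis[(tert-butyldimethylsilyl)oxy]chromane | CC(C)(C)[Si](C)(C)O[C@@H]1[C@@H](c2ccc(OCc3ccccc3)c(OCc3ccccc3)c2)Oc2cc(OCc3ccccc3)cc(OCc3ccccc3)c2[C@@H]1O[Si](C)(C)C(C)(C)C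
F8 | step 17 | (2R,3S,4S)-5,7-bis(benzyloxy)-2-[3,4-bis(benzyloxy)phenyl]chromane-3,4-diol | O[C@@H]1[C@@H](c2ccc(OCc3ccccc3)c(OCc3ccccc3)c2)Oc2cc(OCc3ccccc3)cc(OCc3ccccc3)c2[C@@H]1O
F9 | step 20 | (2R,3R,4S)-4-[(tert-butyldimethylsilyl)oxy]-2-(3,4-dihydroxyphenyl)-5,7-dihydroxychroman-3-yl 3,4,5-trihydroxybenzoate | O=C(O[C@@H]1[C@@H](c2ccc(O)c(O)c2)Oc2cc(O)cc(O)c2[C@@H]1O[Si](C)(C)C(C)(C)C)c1cc(O)c(O)c(O)c1
A1 | alternative 1 | (2R,3S,4S)-5,7-bis(benzyloxy)-2-[3,4-bis(benzyloxy)phenyl]chromane-3,4-diol | O[C@@H]1[C@@H](c2ccc(OCc3ccccc3)c(OCc3ccccc3)c2)Oc2cc(OCc3ccccc3)cc(OCc3ccccc3)c2[C@@H]1O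
A2 | alternative 1 | (2S)-5,7-bis(benzyloxy)-2-[3,4-bis(benzyloxy)phenyl]-2H-chromene | [C@H]1(c2ccc(OCc3ccccc3)c(OCc3ccccc3)c2)Oc2cc(OCc3ccccc3)cc(OCc3ccccc3)c2C=C1
A3 | alternative 2 | (2R,3R)-2-[3,4-bis(benzyloxy)phenyl]-5,7-dihydroxy-4-oxochroman-3-yl 3,4,5-tris(benzyloxy)benzoate | O=C(O[C@@H]1[C@@H](c2ccc(OCc3ccccc3)c(OCc3ccccc3)c2)Oc2cc(O)cc(O)c2C1=O)c1cc(OCc2ccccc2)c(OCc2ccccc2)c(OCc2ccccc2)c1
A4 | alternative 2 | (2R,3R)-2-[3,4-bis(benzyloxy)phenyl]-5-bromo-4-oxo-3,4-dihydro-2H-pyran-3-yl 3,4,5-tris(benzyloxy)benzoate | O=C(O[C@@H]1[C@@H](c2ccc(OCc3ccccc3)c(OCc3ccccc3)c2)OC=C(Br)C1=O)c1cc(OCc2ccccc2)c(OCc2ccccc2)c(OCc2ccccc2)c1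
A5 | alternative 2 | 1-methoxy-1,3-bis(trimethylsilyloxy)buta-1,3-diene (ketene acetal geometry not defined) | COC(O[Si](C)(C)C)=CC(=C)O[Si](C)(C)C
A6 | alternative 3 | (2R,3S,4S)-5,7-bis(benzyloxy)-2-[3,4-bis(benzyloxy)phenyl]-4-hydroxychroman-3-yl 3,4,5-tris(benzyloxy)benzoate | O=C(O[C@@H]1[C@@H](c2ccc(OCc3ccccc3)c(OCc3ccccc3)c2)Oc2cc(OCc3ccccc3)cc(OCc3ccccc3)c2[C@@H]1O)c1cc(OCc2ccccc2)c(OCc2ccccc2)c(OCc2ccccc2)c1
A7 | alternative 3 | (2R,3R)-3-[3,5-bis(benzyloxy)phenoxy]-3-[3,4-bis(benzyloxy)phenyl]-1-oxopropan-2-yl 3,4,5-tris(benzyloxy)benzoate | O=C(O[C@@H](C=O)[C@@H](c1ccc(OCc2ccccc2)c(OCc2ccccc2)c1)Oc1cc(OCc2ccccc2)cc(OCc2ccccc2)c1)c1cc(OCc2ccccc2)c(OCc2ccccc2)c(OCc2ccccc2)c1
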